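**Plan**

- Retrosynthesis cuts, in this order: the ester joining the two halves (acyl–O bond at the primary carbinol CH2), the C(=O)–O bond of the seven-membered lactone, the side-chain CH=C bond of each half (Wittig), and in each carbocycle the two ring bonds on either side of the CH–CH unit that carries the carboxyl carbon ([4+2]).
- Enabling feature: in the lactone-fused cyclohexane the two ring-fusion CH groups are cis and alpha,beta to the lactone C=O (a butenolide C=C in disguise). The other four ring carbons, iPr–CH–CH2–CH2–C(OH)(CH2O), are a 1-oxygenated diene whose carbinol O and CH2O can be tied into a five-membered carbonate on a Z-enol. The cyclohexene of the other half is the antipodal adduct after loss of that carboxyl carbon.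
- Forward: one diene and the two antipodes of 5-menthyloxyfuran-2(5H)-one give both six-membered rings by Diels–Alder reaction; each adduct is then hydrogenated (helper C=C), hydrolysed at the acetal and olefinated.
- Western half: the carbonate is opened to the diol. Eastern half: the steering carboxyl leaves as CO2 (iododecarboxylation, then Zn elimination of the carbonate oxygen), which forms the ring alkene. The halves are joined by esterification, the seven-membered lactone closes afterwards, and desilylation ends the route.
- Stereochemistry: all four ring stereocentres of the western half arise in the cycloaddition (E-isopropyl and Z-enol-oxygen diene geometry, cis dienophile, endo mode, attack anti to the menthyloxy group). Absolute configuration comes from (+)-menthol (west) and (−)-menthol (east); both trisubstituted alkenes come from the stabilised ylide.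

Key step: step 7

Remark: the lactols from acetal hydrolysis are anomer mixtures and the secondary iodide is an epimer mixture; these centres become sp2 or are lost later, so their SMILES leave them undefined.

**Route**

Step 1
Reactants: 1 3-methylbut-1-yne
Product: 3 (E)-1-iodo-3-methylbut-1-ene, via (E)-alkenylzirconocene chloride 2 (not isolated)
Conditions: Cp2Zr(H)Cl, CH2Cl2, rt; then I2, 0 °C
Reagents that add atoms: iodine, II
Why: syn hydrozirconation of the terminal alkyne places Zr on the terminal carbon and iodinolysis proceeds with retention, which should give the E-alkenyl iodide (hydrozirconation–iodination).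

Step 2
Reactants: 3 (E)-1-iodo-3-methylbut-1-ene, 4 prop-2-yn-1-ol
Product: 5 (E)-6-methylhept-4-en-2-yn-1-ol
Conditions: PdCl2(PPh3)2 (2 mol %), CuI (4 mol %), Et3N, THF, rt
Reagents that add atoms: none
Why: Sonogashira coupling; oxidative addition of the alkenyl iodide to zerovalent palladium and reductive elimination both retain the E geometry.

Step 3
Reactants: 5 (E)-6-methylhept-4-en-2-yn-1-ol
Product: 6 (Z)-4-[(E)-4-methylpent-2-en-1-ylidene]-1,3-dioxolan-2-one (diene)
Conditions: AgOAc (10 mol %), DBU, CO2 (10 atm), toluene, rt
Reagents that add atoms: carbon dioxide, O=C=O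
Why: carboxylative cyclisation of a propargylic alcohol; the carbonate anion adds 5-exo-dig anti to the silver-activated alkyne, so the enol oxygen ends cis to the alkenyl chain (Z), the geometry the key step needs.

Step 4
Reactants: 7 5-hydroxyfuran-2(5H)-one, 8 (+)-menthol
Product: 9 (5S)-5-[(1S,2R,5S)-menthyloxy]furan-2(5H)-one
Conditions: camphorsulfonic acid (cat.), toluene, reflux (−H2O); crystallisation from petroleum ether
Reagents that add atoms: none
Why: acid-catalysed acetalisation of the pseudo-acid; the acetal centre epimerises through the oxocarbenium ion and the (5S) diastereomer should be collected by crystallisation-driven equilibration.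

Step 5
Reactants: 10 (2-hydroxyethyl)triphenylphosphonium bromide
Product: 11 [2-(tert-butyldimethylsilyloxy)ethyl]triphenylphosphonium bromide
Conditions: TBSCl, imidazole, CH2Cl2, rt
Reagents that add atoms: tert-butyl(chloro)dimethylsilane, CC(C)(C)[Si](C)(C)Cl
Why: standard silylation of a primary alcohol; the phosphonium centre is inert.

Step 6
Reactants: 11 [2-(tert-butyldimethylsilyloxy)ethyl]triphenylphosphonium bromide
Product: 13 tert-butyl 3-(tert-butyldimethylsilyloxy)-2-(triphenylphosphoranylidene)propanoate, via silyloxyethylidene phosphorane 12 (not isolated)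
Conditions: NaN(SiMe3)2 (1.0 equiv), THF, −78 °C; then Boc2O, −78 → 0 °C
Reagents that add atoms: di-tert-butyl dicarbonate, CC(C)(C)OC(=O)OC(=O)OC(C)(C)C
Why: C-acylation of an alkylidenephosphorane by a carbonic acid derivative; the tert-butoxide released from the leaving group removes the remaining alpha-proton, so the ester-stabilised ylide should result (ylide acylation with transylidation).

Step 7
Reactants: 6 diene, 9 (5S)-5-menthyloxyfuranone
Product: 14 western cycloadduct
Conditions: toluene (2 M), BHT (cat.), 120 °C, sealed tube
Reagents that add atoms: none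
Why: Concerted, asynchronous [4+2] cycloaddition in which the isopropyl-bearing diene terminus (the nucleophilic end of the 1-oxygenated diene) bonds to the beta-carbon of the butenolide and the enol-carbonate carbon bonds to the alpha-carbon, so both ring bonds flanking the lactone CH–CH unit form in one operation; the closest known reaction type is the thermal Diels–Alder reaction of 1-acyloxy-1,3-dienes with 5-alkoxyfuran-2(5H)-ones. The cyclohexene ring closes by intermolecular [4+2] cycloaddition, suprafacial on both partners, with the lactone ring carried in cis-fused. The isopropyl stereocentre follows from the E alkene, the two ring-fusion centres from the cis butenolide double bond and the fully substituted carbinol centre from the Z enol geometry (oxygen inside, CH2 outside), all four being related by the endo transition state, and the absolute sense is set by approach anti to the menthyloxy group. The step needs ortho regioselectivity (secured by the enol oxygen), endo selectivity (lactone carbonyl under the diene), pi-facial selectivity (the acetal substituent shields one face) and an accessible s-cis diene (the inside oxygen is pinned back in the five-membered carbonate, so it faces only a hydrogen).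

Step 8
Reactants: 14 western cycloadduct
Product: 15 saturated western adduct
Conditions: H2 (1 atm), 5% Rh/Al2O3, EtOAc, rt
Reagents that add atoms: none
Why: heterogeneous hydrogenation of the only C=C removes the helper unsaturation; Rh/Al2O3 should leave the allylic C–O bond of the carbonate intact, and no stereocentre is formed.

Step 9
Reactants: 15 saturated western adduct
Product: 16 western lactol
Conditions: TFA/H2O (4:1), 50 °C
Reagents that add atoms: water, O
Why: acid hydrolysis of the mixed acetal releases the auxiliary and gives the pseudo-acid (hydroxy lactone in equilibrium with the aldehyde acid); cyclic carbonates resist aqueous acid.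

Step 10
Reactants: 16 western lactol, 13 stabilised ylide
Product: 17 western seco acid
Conditions: toluene, 80 °C
Reagents that add atoms: none
Why: Wittig reaction of the open aldehyde form with the alpha-substituted ester-stabilised ylide, assisted by the substrate's own carboxylic acid; such ylides place the ester trans to the aldehyde substituent, which sets the E double bond (CH2OTBS cis to the ring).

Step 11
Reactants: 17 western seco acid
Product: 18 western tert-butyl ester
Conditions: tert-butyl 2,2,2-trichloroacetimidate, cyclohexane/CH2Cl2, rt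
Reagents that add atoms: tert-butyl 2,2,2-trichloroacetimidate, CC(C)(C)OC(=N)C(Cl)(Cl)Cl
Why: O-alkylation of the acid by the imidate needs no carboxyl activation, so beta-elimination of the carbonate is avoided, and the tert-butyl ester should resist attack by the neighbouring CH2OH in the following steps.

Step 12
Reactants: 18 western tert-butyl ester
Product: 19 western diol
Conditions: K2CO3 (0.2 equiv), MeOH, 0 °C
Reagents that add atoms: none
Why: base-catalysed methanolysis of the five-membered carbonate (transesterification) frees the tertiary and primary hydroxyls with both stereocentres untouched; tert-butyl esters and the silyl ether are inert at 0 °C.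

Step 13
Reactants: 7 5-hydroxyfuran-2(5H)-one, 20 (−)-menthol
Product: 21 (5R)-5-[(1R,2S,5R)-menthyloxy]furan-2(5H)-one
Conditions: camphorsulfonic acid (cat.), toluene, reflux (−H2O); crystallisation from petroleum ether
Reagents that add atoms: none
Why: same acetalisation with crystallisation-driven equilibration as step 4, here giving the (5R) antipode.

Step 14
Reactants: 6 diene, 21 (5R)-5-menthyloxyfuranone
Product: 22 eastern cycloadduct (enantiomer of 14)
Conditions: toluene (2 M), BHT (cat.), 120 °C, sealed tube
Reagents that add atoms: none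
Why: the same endo Diels–Alder reaction in the mirror-image series; approach anti to the menthyloxy group of the (5R)-furanone sets the isopropyl and acetal-bearing centres in the sense required for the eastern ring.

Step 15
Reactants: 22 eastern cycloadduct
Product: 23 saturated eastern adduct
Conditions: H2 (1 atm), 5% Rh/Al2O3, EtOAc, rt
Reagents that add atoms: none
Why: hydrogenation of the helper C=C as in step 8, without hydrogenolysis of the allylic carbonate.

Step 16
Reactants: 23 saturated eastern adduct
Product: 24 eastern lactol
Conditions: TFA/H2O (4:1), 50 °C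
Reagents that add atoms: water, O
Why: acetal hydrolysis as in step 9, releasing (−)-menthol and the pseudo-acid.

Step 17
Reactants: 24 eastern lactol, 13 stabilised ylide
Product: 25 eastern seco acid (enantiomer of 17)
Conditions: toluene, 80 °C
Reagents that add atoms: none
Why: E-selective Wittig reaction of the aldehyde form as in step 10, which builds the acrylate side chain of the eastern half.

Step 18
Reactants: 25 eastern seco acid
Product: 26 eastern iodide
Conditions: N-iodosuccinimide, ClCH2CH2Cl, visible light, reflux
Reagents that add atoms: N-iodosuccinimide, O=C1CCC(=O)N1I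
Why: radical iododecarboxylation through the acyl hypoiodite (Hunsdiecker-type) replaces the carboxyl carbon by iodine; the electron-poor acrylate C=C should not be iodinated and the new C–I configuration is irrelevant.

Step 19
Reactants: 26 eastern iodide
Product: 27 eastern hydroxy ester
Conditions: Zn dust, AcOH, THF, rt
Reagents that add atoms: none
Why: zinc-mediated reductive beta-elimination of a beta-iodo carbonate; insertion at C–I and expulsion of the vicinal carbonate oxygen form the ring C=C regiospecifically, and the carbonic half-ester loses CO2 to free the CH2OH.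

Step 20
Reactants: 27 eastern hydroxy ester
Product: 28 eastern dihydroxy acid
Conditions: TFA/CH2Cl2/H2O (10:10:1), 0 °C → rt
Reagents that add atoms: none
Why: acidolysis of the tert-butyl ester and the silyl ether under conditions that should not isomerise the base-sensitive skipped diene.

Step 21
Reactants: 28 eastern dihydroxy acid
Product: 30 eastern acid (bis-TBDPS ether), via tris-silyl ester 29 (not isolated)
Conditions: TBDPSCl (3.3 equiv), imidazole, DMF, rt; then AcOH/THF/H2O
Reagents that add atoms: tert-butyl(chloro)diphenylsilane, CC(C)(C)[Si](Cl)(c1ccccc1)c1ccccc1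
Why: exhaustive silylation followed by hydrolysis of the labile silyl ester leaves both primary hydroxyls as acid-stable TBDPS ethers and the acid free.

Step 22
Reactants: 19 western diol, 30 eastern acid
Product: 32 coupled ester, via mixed anhydride 31 (not isolated)
Conditions: 2-methyl-6-nitrobenzoic anhydride (MNBA), DMAP (cat.), Et3N, CH2Cl2, rt
Reagents that add atoms: none
Why: Shiina esterification; DMAP transfers the acyl group of the mixed anhydride to the primary hydroxyl, the tertiary hydroxyl is too hindered to react and the tert-butyl ester blocks lactonisation.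

Step 23
Reactants: 32 coupled ester
Product: 33 hydroxy diacid
Conditions: TFA/CH2Cl2/H2O (10:30:1), 0 °C → rt
Reagents that add atoms: none
Why: acidolysis removes both tert-butyl esters and the primary TBS ether, whereas TBDPS ethers survive TFA, so only the western allylic hydroxyl is freed.

Step 24
Reactants: 33 hydroxy diacid
Product: 35 bis-TBDPS ether of the target, via mixed anhydride 34 (not isolated)
Conditions: MNBA, DMAP, CH2Cl2 (1 mM), rt, slow addition
Reagents that add atoms: none
Why: Shiina lactonisation; only the ring carboxyl has a hydroxyl within reach (seven-membered closure onto the cis allylic CH2OH), the acrylic acid cannot cyclise and should return as the free acid on work-up, and the trans tertiary hydroxyl cannot form a beta-lactone.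

Step 25
Reactants: 35 bis-TBDPS ether of the target
Product: 36 CNP0361406.12
Conditions: HF·pyridine, pyridine/THF, 0 °C → rt
Reagents that add atoms: none
Why: fluoride cleavage of the two TBDPS ethers under buffered conditions that should leave the esters, the lactone and the aldol-type tertiary alcohol untouched.

**Compound list**

1 | 3-methylbut-1-yne | CC(C)C#C | starting material
2 | chlorobis(cyclopentadienyl)[(E)-3-methylbut-1-enyl]zirconium | CC(C)/C=C/[Zr](Cl)(C1C=CC=C1)C1C=CC=C1 | intermediate
3 | (E)-1-iodo-3-methylbut-1-ene | CC(C)/C=C/I | intermediate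
4 | prop-2-yn-1-ol | C#CCO | starting material
5 | (E)-6-methylhept-4-en-2-yn-1-ol | CC(C)/C=C/C#CCO | intermediate
6 | (Z)-4-[(E)-4-methylpent-2-en-1-ylidene]-1,3-dioxolan-2-one (ring O cis to the alkenyl chain) | CC(C)/C=C/C=C1\OC(=O)OC1 | intermediate
7 | 5-hydroxyfuran-2(5H)-one | O=C1C=CC(O)O1 | starting material
8 | (+)-menthol, (1S,2R,5S) | C[C@H]1CC[C@@H]([C@H](C1)O)C(C)C | starting material
9 | (5S)-5-[(1S,2R,5S)-menthyloxy]furan-2(5H)-one | O=C1C=C[C@@H](O[C@H]2C[C@@H](C)CC[C@@H]2C(C)C)O1 | intermediate
10 | (2-hydroxyethyl)triphenylphosphonium bromide | OCC[P+](c1ccccc1)(c1ccccc1)c1ccccc1.[Br-] | starting material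
11 | [2-(tert-butyldimethylsilyloxy)ethyl]triphenylphosphonium bromide | CC(C)(C)[Si](C)(C)OCC[P+](c1ccccc1)(c1ccccc1)c1ccccc1.[Br-] | intermediate
12 | [2-(tert-butyldimethylsilyloxy)ethylidene]triphenylphosphorane | CC(C)(C)[Si](C)(C)OCC=P(c1ccccc1)(c1ccccc1)c1ccccc1 | intermediate
13 | tert-butyl 3-(tert-butyldimethylsilyloxy)-2-(triphenylphosphoranylidene)propanoate | CC(C)(C)OC(=O)C(CO[Si](C)(C)C(C)(C)C)=P(c1ccccc1)(c1ccccc1)c1ccccc1 | intermediate
14 | western cycloadduct: 4-isopropyl-3-(d-menthyloxy)-3a,4,7,7a-tetrahydroisobenzofuran-1(3H)-one whose C-7 is the spiro C-4 of a 1,3-dioxolan-2-one (carbonate O on C-7); H-3a, H-4 and H-7a cis, carbonate CH2 cis to the lactone C=O, menthyloxy trans to C-4 | CC(C)[C@H]1C=C[C@@](O3)(COC3=O)[C@H]2C(=O)O[C@H](O[C@H]4C[C@@H](C)CC[C@@H]4C(C)C)[C@@H]12 | intermediate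
15 | saturated western adduct: 5,6-dihydro derivative of 14, same configuration | CC(C)[C@H]1CC[C@@](O3)(COC3=O)[C@H]2C(=O)O[C@H](O[C@H]4C[C@@H](C)CC[C@@H]4C(C)C)[C@@H]12 | intermediate
16 | western lactol: 3-hydroxy analogue of 15 (anomer mixture) | CC(C)[C@H]1CC[C@@](O3)(COC3=O)[C@H]2C(=O)OC(O)[C@@H]12 | intermediate
17 | western seco acid: cyclohexane spiro-fused to a 1,3-dioxolan-2-one and carrying, on the next three ring carbons, CO2H, the (E)-CH=C(CO2tBu)CH2OTBS side chain and isopropyl, all cis to one another and to the carbonate CH2 | CC(C)[C@H]1CC[C@@](O2)(COC2=O)[C@@H](C(=O)O)[C@H]1/C=C(\CO[Si](C)(C)C(C)(C)C)C(=O)OC(C)(C)C | intermediate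
18 | western tert-butyl ester: tert-butyl ester of the ring carboxyl of 17 | CC(C)[C@H]1CC[C@@](O2)(COC2=O)[C@@H](C(=O)OC(C)(C)C)[C@H]1/C=C(\CO[Si](C)(C)C(C)(C)C)C(=O)OC(C)(C)C | intermediate
19 | western diol: 18 with the carbonate opened to tertiary OH and CH2OH (OH trans to the ester, CH2OH cis) | CC(C)[C@H]1CC[C@@](O)(CO)[C@@H](C(=O)OC(C)(C)C)[C@H]1/C=C(\CO[Si](C)(C)C(C)(C)C)C(=O)OC(C)(C)C | intermediate
20 | (−)-menthol, (1R,2S,5R) | C[C@@H]1CC[C@H]([C@@H](C1)O)C(C)C | starting material
21 | (5R)-5-[(1R,2S,5R)-menthyloxy]furan-2(5H)-one | O=C1C=C[C@H](O[C@@H]2C[C@H](C)CC[C@H]2C(C)C)O1 | intermediate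
22 | eastern cycloadduct: enantiomer of 14 | CC(C)[C@@H]1C=C[C@](O3)(COC3=O)[C@@H]2C(=O)O[C@@H](O[C@@H]4C[C@H](C)CC[C@H]4C(C)C)[C@H]12 | intermediate
23 | saturated eastern adduct: enantiomer of 15 | CC(C)[C@@H]1CC[C@](O3)(COC3=O)[C@@H]2C(=O)O[C@@H](O[C@@H]4C[C@H](C)CC[C@H]4C(C)C)[C@H]12 | intermediate
24 | eastern lactol: enantiomer of 16 (anomer mixture) | CC(C)[C@@H]1CC[C@](O3)(COC3=O)[C@@H]2C(=O)OC(O)[C@H]12 | intermediate
25 | eastern seco acid: enantiomer of 17 | CC(C)[C@@H]1CC[C@](O2)(COC2=O)[C@H](C(=O)O)[C@@H]1/C=C(\CO[Si](C)(C)C(C)(C)C)C(=O)OC(C)(C)C | intermediate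
26 | eastern iodide: 25 with CO2H replaced by I (epimer mixture at C–I) | CC(C)[C@@H]1CC[C@](O2)(COC2=O)C(I)[C@@H]1/C=C(\CO[Si](C)(C)C(C)(C)C)C(=O)OC(C)(C)C | intermediate
27 | eastern hydroxy ester: tert-butyl (E)-3-[cis-3-(hydroxymethyl)-6-isopropylcyclohex-2-en-1-yl]-2-(tert-butyldimethylsilyloxymethyl)prop-2-enoate | CC(C)[C@@H]1CCC(CO)=C[C@@H]1/C=C(\CO[Si](C)(C)C(C)(C)C)C(=O)OC(C)(C)C | intermediate
28 | eastern dihydroxy acid: (E)-2-(hydroxymethyl)-3-[cis-3-(hydroxymethyl)-6-isopropylcyclohex-2-en-1-yl]prop-2-enoic acid | CC(C)[C@@H]1CCC(CO)=C[C@@H]1/C=C(\CO)C(=O)O | intermediate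
29 | tris-silyl ester: bis-TBDPS ether TBDPS ester of 28 | CC(C)[C@@H]1CCC(CO[Si](c2ccccc2)(c2ccccc2)C(C)(C)C)=C[C@@H]1/C=C(\CO[Si](c2ccccc2)(c2ccccc2)C(C)(C)C)C(=O)O[Si](c2ccccc2)(c2ccccc2)C(C)(C)C | intermediate
30 | eastern acid: bis-TBDPS ether of 28 | CC(C)[C@@H]1CCC(CO[Si](c2ccccc2)(c2ccccc2)C(C)(C)C)=C[C@@H]1/C=C(\CO[Si](c2ccccc2)(c2ccccc2)C(C)(C)C)C(=O)O | intermediate
31 | mixed anhydride of 30 with 2-methyl-6-nitrobenzoic acid | CC(C)[C@@H]1CCC(CO[Si](c2ccccc2)(c2ccccc2)C(C)(C)C)=C[C@@H]1/C=C(\CO[Si](c2ccccc2)(c2ccccc2)C(C)(C)C)C(=O)OC(=O)c2c(C)cccc2[N+](=O)[O-] | intermediate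
32 | coupled ester: 19 acylated at the primary hydroxyl by 30 | CC(C)[C@H]1CC[C@@](O)(COC(=O)/C(=C/[C@H]2C=C(CO[Si](c3ccccc3)(c3ccccc3)C(C)(C)C)CC[C@H]2C(C)C)CO[Si](c2ccccc2)(c2ccccc2)C(C)(C)C)[C@@H](C(=O)OC(C)(C)C)[C@H]1/C=C(\CO[Si](C)(C)C(C)(C)C)C(=O)OC(C)(C)C | intermediate
33 | hydroxy diacid: 32 with both tert-butyl esters and the TBS ether removed | CC(C)[C@H]1CC[C@@](O)(COC(=O)/C(=C/[C@H]2C=C(CO[Si](c3ccccc3)(c3ccccc3)C(C)(C)C)CC[C@H]2C(C)C)CO[Si](c2ccccc2)(c2ccccc2)C(C)(C)C)[C@@H](C(=O)O)[C@H]1/C=C(\CO)C(=O)O | intermediate
34 | mixed anhydride of the ring carboxyl of 33 with 2-methyl-6-nitrobenzoic acid | CC(C)[C@H]1CC[C@@](O)(COC(=O)/C(=C/[C@H]2C=C(CO[Si](c3ccccc3)(c3ccccc3)C(C)(C)C)CC[C@H]2C(C)C)CO[Si](c2ccccc2)(c2ccccc2)C(C)(C)C)[C@@H](C(=O)OC(=O)c2c(C)cccc2[N+](=O)[O-])[C@H]1/C=C(\CO)C(=O)O | intermediate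
35 | bis-TBDPS ether of the target (both eastern CH2OH groups silylated) | CC(C)[C@H]1CC[C@@](O)(COC(=O)/C(=C/[C@H]2C=C(CO[Si](c3ccccc3)(c3ccccc3)C(C)(C)C)CC[C@H]2C(C)C)CO[Si](c2ccccc2)(c2ccccc2)C(C)(C)C)[C@H]2C(=O)OCC(C(=O)O)=C[C@@H]12 | intermediate
36 | CNP0361406.12 | CC(C)[C@H]1CC[C@@](O)(COC(=O)/C(=C/[C@H]2C=C(CO)CC[C@H]2C(C)C)CO)[C@H]2C(=O)OCC(C(=O)O)=C[C@@H]12 | target

**Count and risks**

Total step count: 25. Longest linear sequence: 15 steps (steps 1–3, 14–21, 22–25).

Step 7 (the same applies to step 14). The diene terminus that must form the fully substituted carbon is hindered, so cycloaddition may be slower than polymerisation or hydrolytic loss of the enol carbonate, and endo selectivity may erode at the temperature needed. Fallback, from 9 back to 14: bromine is added to the double bond of 9 to give 3,4-dibromo-5-(d-menthyloxy)dihydrofuran-2(3H)-one F1, and triethylamine removes HBr to give the more electron-poor dienophile (5S)-3-bromo-5-(d-menthyloxy)furan-2(5H)-one F2. This should add diene 6 at lower temperature with the same regiochemistry and facial sense to give the 7a-bromo cycloadduct F3. Bu3SnH with AIBN then replaces bromine by hydrogen at the ring-fusion carbon, the cis-fused lactone being the product expected from hydrogen delivery to the bicyclic radical, which returns 14.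

Step 10 (the same applies to step 17). The alpha,alpha-disubstituted ylide may react sluggishly with the small open-chain fraction of the hindered lactol, and prolonged heating may epimerise the aldehyde alpha-carbon. Fallback, from 16 back to 17: Takai–Lombardo methylenation (Zn, CH2Br2, TiCl4), a non-basic reagent, converts the aldehyde form of 16 into the vinyl-substituted spiro-carbonate carboxylic acid F4. Cross-metathesis of F4 with tert-butyl 2-{[tert-butyl(dimethyl)silyl]oxymethyl}prop-2-enoate F5 (from tert-butyl 2-(hydroxymethyl)acrylate and TBSCl) is then run with the second-generation Hoveyda–Grubbs catalyst, RuCl2(H2IMes)(=CH-C6H4-2-OiPr). It should give the trisubstituted enoate with the ester trans to the ring, that is 17.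

Step 24. Activation may fall on the acrylic acid as well as on the ring carboxyl, so intermolecular acylation and oligomerisation may compete with the seven-membered ring closure. Fallback, from 33 back to 35: Mitsunobu lactonisation (PPh3, diisopropyl azodicarboxylate, toluene, high dilution) activates the only free primary hydroxyl instead of a carboxyl group. The ring carboxylate can then displace the allylic oxyphosphonium group in a seven-membered closure, and the acrylic acid has no cyclisation available; this fallback makes no new compound, F0.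

Further compounds
F1 | step 7 | 3,4-dibromo-5-(d-menthyloxy)dihydrofuran-2(3H)-one (5S; mixture at C-3 and C-4) | O=C1C(Br)C(Br)[C@@H](O[C@H]2C[C@@H](C)CC[C@@H]2C(C)C)O1
F2 | step 7 | (5S)-3-bromo-5-(d-menthyloxy)furan-2(5H)-one | O=C1C(Br)=C[C@@H](O[C@H]2C[C@@H](C)CC[C@@H]2C(C)C)O1
F3 | step 7 | 7a-bromo cycloadduct (14 with Br in place of H on the ring-fusion carbon next to the lactone C=O) | CC(C)[C@H]1C=C[C@@](O3)(COC3=O)[C@@]2(Br)C(=O)O[C@H](O[C@H]4C[C@@H](C)CC[C@@H]4C(C)C)[C@@H]12
F4 | step 10 | vinyl-substituted spiro-carbonate carboxylic acid (17 with CH=CH2 in place of the acrylate side chain) | CC(C)[C@H]1CC[C@@](O2)(COC2=O)[C@@H](C(=O)O)[C@H]1C=C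
F5 | step 10 | tert-butyl 2-{[tert-butyl(dimethyl)silyl]oxymethyl}prop-2-enoate | C=C(CO[Si](C)(C)C(C)(C)C)C(=O)OC(C)(C)C
F0 | step 24 | none | none
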